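**Target:** (R)-1-(5,8-dihydroxy-1,4-dioxo-1,4-dihydronaphthalen-2-yl)-2,2-dimethylcyclobutyl (Z)-2-methylbut-2-enoate, compound 24.

## The problem

The target is a naphthazarin (quinone ring A fused to dihydroxybenzene ring B) that carries at C2 a cyclobutane whose carbinol carbon C1' is fully substituted. C1' bears the quinone carbon, the angelate oxygen, the ring methylene C2' and the gem-dimethyl carbon C4'; C3' is the second ring methylene. C1' is the only stereocentre (R). Nothing else in the molecule can direct it, so its configuration has to come from a reagent or from a temporary stereocentre that is removed later. Three groups limit the chemistry: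

- The angelate isomerises from Z to E under light, base, nucleophilic catalysts and radicals.
- The tertiary ester on a strained ring next to an arene can ionise in acid.
- The naphthazarin is redox-active and electrophilic, so it cannot be carried through organometallic, photochemical or radical steps.

The ring itself is a 1-aryl-2,2-dimethylcyclobutanol, in which a quaternary carbinol sits beside a quaternary carbon in a four-membered ring. A direct ring closure would therefore have to form a bond to one of two crowded centres. The feature that opens a way round this is the C3'–C4' bond, which joins a methylene to the CMe2 carbon. If a carbonyl is inserted between these two atoms, the result is a strain-free cyclopentanone with a single enolisable α-position. A diazo group can then be placed only at C3', and a Wolff shift can only rebuild C3'–C4'.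

## Retrosynthesis

**24 back to 21 (through 22).** The two C=O and two O–H groups of the naphthazarin are masked as four aryl methyl ethers. Quinone 22 and tetramethyl ether 21 follow by two oxidative demethylations, the second passing through diquinone 23. The tetramethoxynaphthalene is chosen over acetal-type masks because it tolerates aryllithium formation, strong base, visible light and thiol radicals, and because its removal is oxidative and not a prolonged acid treatment of the tertiary ester. The forward steps must be brief, and which ring is oxidised first does not matter, because both paths meet at 23.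

**21 back to 18 and 19.** The acyl C–O bond is cut, giving tertiary cyclobutanol 18 and angelic acid 19. The ester is placed after the last photochemical and radical step because the Z-alkene would not survive them. The forward reaction must acylate a very hindered alkoxide without Z/E isomerisation; the mixed anhydride 20 is meant for this.

**18 back to 15 (through 17).** The silyl ether 17 protects the carbinol, and a carboxyl group is added retrosynthetically at C3' to give acid 15. This carbon is the trace of the ring contraction. Its removal by Barton decarboxylation (through ester 16) costs one step and erases the C3' stereocentre, so neither epimer of 15 is wasted.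

**15 back to 13 (key disconnection).** The C3'–C4' bond is cut and C4' is reattached to the carboxyl carbon, which enlarges the cyclobutane to the 2-diazocyclopentanone 13 (ketene 14 is the link). The neighbouring cuts are less attractive. Cutting C1'–C2' or C1'–C4' would create the stereocentre during a strained ring closure, and cutting C2'–C3' leaves no activating group. The chosen cut leaves C1' untouched. It replaces a four-membered ring by a five-membered one. It also turns the stereochemical problem into the addition of an aryl nucleophile to a cyclopentanone. The forward reaction must favour the 1,2-shift of C4' over hydride shift from C2'.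

**13 back to 11.** The C=N2 bond is removed to give ketone 11. Its carbonyl lies between CMe2 and CH2, so diazo transfer (through the trifluoroacetyl ketone 12) can occur at one carbon only.

**11 back to 8 (through 10 and 9).** The O–Si bond at C1' is cut (10), the ketone is reduced to the secondary carbinol (9) and that carbinol is silylated (8). The future carbonyl carbon thus serves as a temporary stereocentre: it differentiates the two faces of the neighbouring ketone and is oxidised away afterwards. The tertiary alcohol is silylated only after the oxidation, and this silyl ether blocks retro-aldol cleavage in the basic steps.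

**8 back to 3 and 5.** The aryl–C1' bond is cut. The aryl group comes from bromide 5 by way of aryllithium 6 and organocerium 7, and the electrophile is silyloxy ketone 3. An organometallic addition is preferred to a Friedel–Crafts-type bond formation because it fixes the position on the arene and gives the tertiary alcohol directly. The forward step needs 1,2-addition without enolisation and attack on one face.

**3 back to 1, and 5 back to 4.** Ketone 3 is the silyl ether of hydroxy ketone 2, which comes from the prochiral dione 1 by enantioselective reduction of one of two homotopic carbonyls. Bromide 5 comes from symmetrical arene 4, whose four ring CH positions are equivalent. All three starting materials (1, 4, 19) are commercial.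

## Roads not taken

**Alternative 1:** Alkyne insertion into a phthaloylcobalt complex.
- **Cut and key step.** The two bonds of ring A that join the carbonyl carbons to C2 and C3 are cut. Forward, benzocyclobutenedione A2 and CoCl(PPh3)3 give a phthaloylcobalt complex, which inserts the terminal alkyne A3 (with AgBF4) to give quinone A1 directly.
- **Merits.** The route is convergent, and A2 is symmetrical, so there is no regiochemical question. The quinone arrives at the right oxidation level, so no oxidative demethylation is needed.
- **Weak points.** The stereocentre must already be present in A3. That requires an enantioselective ethynylation of 2,2-dimethylcyclobutanone A4, in which a catalyst must distinguish CMe2 from CH2 on a small strained ketone. This is not a routine transformation, so a resolution would probably be needed. The alkyne is flanked by a quaternary carbon bearing an ester, which should slow insertion and invites ionisation of the propargylic ester by the silver salt. The metal is stoichiometric, and the final acetal removal needs acid.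
- **Comparison.** In convergence and step count this road is better. The chosen plan sets against it a configuration that comes from a standard ketone reduction, and no stoichiometric transition metal.

**Alternative 2:** Ring-contracting boronate 1,2-shift from a benzylic carbamate.
- **Cut and key step.** The bond between the carbinol carbon and the CMe2 carbon is cut. Forward, the secondary benzylic carbamate A6 is lithiated with LiN(iPr)2 and trapped by its own pinacol boronate to a five-membered borate. The ring B–C bond then shifts to the benzylic carbon with loss of carbamate, giving cyclobutylboronate A5, which is oxidised to the tertiary alcohol with retention. With retention in the borylation and anti migration, the (S)-carbamate A6 is the one that leads to (S)-A5.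
- **Merits.** The chirality comes from an easily made secondary benzylic alcohol. No carbon is added and then removed, so atom economy is better than in the chosen plan.
- **Weak points.** Contraction of a cyclic borate to a four-membered ring, with a tertiary alkyl group migrating to a tertiary benzylic carbon, is not an established reaction class. The ortho-methoxy arene invites competing ring lithiation and carbamoyl migration. An electron-rich benzylic borate tends to react through reversible or ionising paths that erode enantiopurity.
- **Comparison.** The chosen plan spends two extra steps on adding and deleting the carboxyl carbon. Its key step, however, is a known reaction type on the same ring sizes.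

**Alternative 3:** Moore ring expansion of an aryl hydroxycyclobutenone.
- **Cut and key step.** The bond between C1 and C8a of ring A is cut. Forward, heating the 4-aryl-4-hydroxycyclobutenone A8 opens it to a vinylketene, whose ketene carbon bonds to the free ortho carbon of the aryl group. This gives hydroquinone A7, which is oxidised and deprotected.
- **Merits.** The reaction is well established for naphthoquinones, the regiochemistry is fixed by the cyclobutenone, and again no oxidative demethylation is needed.
- **Weak points.** A8 would come from aryllithium A10 and cyclobutenedione A9. The aryllithium must choose one of two unlike carbonyls and leave the angelate ester alone. The thermolysis then heats a tertiary ester on a strained ring to well above 100 °C. The chiral cyclobutanol fragment has the same unsolved origin as in Alternative 1.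
- **Comparison.** The endgame would be milder than the one chosen. The chosen plan sets against it the late introduction of the angelate, after every organometallic, photochemical and thermal step.

Key step: step 9

Assumption: the aryl nucleophile is taken to enter ketone 3 anti to the C3 silyloxy group, which is why the (S)-configured relay centre is installed in step 1.

Remark: the CIP descriptor of C1' changes between R and S along the route (8, 9: R; 10 to 13: S; 14 onwards: R). This reflects only the changing priority of the CMe2 branch; the spatial arrangement is never altered.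

## Route

Step 1
Reactants: 1 2,2-dimethylcyclopentane-1,3-dione
Product: 2 (S)-3-hydroxy-2,2-dimethylcyclopentan-1-one
Conditions: (R)-2-methyl-CBS-oxazaborolidine (cat.), catecholborane, toluene, −78 °C; aqueous work-up
Reagents that add atoms: none
Why: Corey–Bakshi–Shibata reduction of one of two homotopic carbonyls; with the quaternary carbon as the large group the (R)-catalyst should deliver hydride to give the (S)-carbinol, and catecholborane at low temperature limits reduction of the second carbonyl.

Step 2
Reactants: 2 (S)-3-hydroxy-2,2-dimethylcyclopentan-1-one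
Product: 3 (S)-3-[(tert-butyldimethylsilyl)oxy]-2,2-dimethylcyclopentan-1-one
Conditions: TBSCl, imidazole, DMF, rt
Reagents that add atoms: tert-butyldimethylsilyl chloride, CC(C)(C)[Si](C)(C)Cl
Why: Standard imidazole-mediated silylation of a secondary alcohol; the silyl ether prevents quenching of the aryl-metal reagent and retro-aldol opening, and supplies the bulk that should differentiate the ketone faces.

Step 3
Reactants: 4 1,4,5,8-tetramethoxynaphthalene
Product: 5 2-bromo-1,4,5,8-tetramethoxynaphthalene
Conditions: NBS (1 equiv), CH2Cl2, rt
Reagents that add atoms: N-bromosuccinimide, O=C1CCC(=O)N1Br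
Why: Electrophilic aromatic bromination of an electron-rich arene whose four ring CH positions are equivalent, so a single monobromide should form and the first bromine slows a second substitution.

Step 4
Reactants: 5 2-bromo-1,4,5,8-tetramethoxynaphthalene; 3 (S)-3-[(tert-butyldimethylsilyl)oxy]-2,2-dimethylcyclopentan-1-one
Product: 8 (1R,3S)-3-[(tert-butyldimethylsilyl)oxy]-2,2-dimethyl-1-(1,4,5,8-tetramethoxynaphthalen-2-yl)cyclopentan-1-ol, via aryllithium 6 (not isolated), via arylcerium dichloride 7 (not isolated)
Conditions: 5, n-BuLi, THF, −78 °C; CeCl3 (anhydrous), −78 °C; then 3, −78 °C; aq NH4Cl; chromatographic removal of the minor diastereomer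
Reagents that add atoms: n-butyllithium, [Li]CCCC (Li in 6 only); cerium trichloride, Cl[Ce](Cl)Cl (Ce and Cl in 7 only)
Why: Lithium–bromine exchange, transmetalation and 1,2-addition of the organocerium reagent, which is weakly basic and so should add to the hindered ketone without enolising its α-methylene; the aryl group is expected to enter anti to the C3 silyloxy group, which sets C1 (the future C1') as R.

Step 5
Reactants: 8 (1R,3S)-3-[(tert-butyldimethylsilyl)oxy]-2,2-dimethyl-1-(1,4,5,8-tetramethoxynaphthalen-2-yl)cyclopentan-1-ol
Product: 9 (1R,3S)-2,2-dimethyl-1-(1,4,5,8-tetramethoxynaphthalen-2-yl)cyclopentane-1,3-diol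
Conditions: Bu4NF, THF, rt
Reagents that add atoms: none
Why: Fluoride-induced cleavage of a secondary silyl ether; the conditions are basic and mild, so the acid-sensitive tertiary benzylic alcohol is not at risk.

Step 6
Reactants: 9 (1R,3S)-2,2-dimethyl-1-(1,4,5,8-tetramethoxynaphthalen-2-yl)cyclopentane-1,3-diol
Product: 10 (S)-3-hydroxy-2,2-dimethyl-3-(1,4,5,8-tetramethoxynaphthalen-2-yl)cyclopentan-1-one
Conditions: Pr4N[RuO4] (cat.), N-methylmorpholine N-oxide, 4 Å MS, CH2Cl2, rt
Reagents that add atoms: none
Why: Ley–Griffith oxidation; only the secondary alcohol can be oxidised, and the neutral medium should leave the β-hydroxy ketone free of retro-aldol cleavage and the electron-rich arene untouched.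

Step 7
Reactants: 10 (S)-3-hydroxy-2,2-dimethyl-3-(1,4,5,8-tetramethoxynaphthalen-2-yl)cyclopentan-1-one
Product: 11 (S)-2,2-dimethyl-3-(1,4,5,8-tetramethoxynaphthalen-2-yl)-3-[(triethylsilyl)oxy]cyclopentan-1-one
Conditions: Et3SiOTf, 2,6-lutidine, CH2Cl2, −78 to 0 °C
Reagents that add atoms: triethylsilyl trifluoromethanesulfonate, CC[Si](CC)(CC)OS(=O)(=O)C(F)(F)F
Why: Silyl triflate silylation, the standard method for hindered tertiary alcohols; capping the oxygen removes the retro-aldol pathway before the basic steps that follow.

Step 8
Reactants: 11 (S)-2,2-dimethyl-3-(1,4,5,8-tetramethoxynaphthalen-2-yl)-3-[(triethylsilyl)oxy]cyclopentan-1-one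
Product: 13 (S)-2-diazo-5,5-dimethyl-4-(1,4,5,8-tetramethoxynaphthalen-2-yl)-4-[(triethylsilyl)oxy]cyclopentan-1-one, via trifluoroacetyl ketone 12 (not isolated)
Conditions: LiN(SiMe3)2, THF, −78 °C; CF3CO2CH2CF3; then MsN3, Et3N, H2O, MeCN, rt
Reagents that add atoms: 2,2,2-trifluoroethyl trifluoroacetate, O=C(OCC(F)(F)F)C(F)(F)F (CF3CO in 12 only); methanesulfonyl azide, CS(=O)(=O)N=[N+]=[N-] (N2 in 13)
Why: Regitz diazo transfer in its detrifluoroacetylative form; the enolate can form only at the single α-methylene, the trifluoroacetyl group activates that carbon and leaves as the sulfonyl trifluoroacetamide, and the silyloxy group lies γ to the enolate carbon, so it cannot be eliminated.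

Step 9
Reactants: 13 (S)-2-diazo-5,5-dimethyl-4-(1,4,5,8-tetramethoxynaphthalen-2-yl)-4-[(triethylsilyl)oxy]cyclopentan-1-one
Product: 15 (1RS,3R)-2,2-dimethyl-3-(1,4,5,8-tetramethoxynaphthalen-2-yl)-3-[(triethylsilyl)oxy]cyclobutane-1-carboxylic acid, via ketene 14 (not isolated)
Conditions: hν (LED, ca. 420–450 nm), THF/H2O, NaHCO3, rt
Reagents that add atoms: water, O
Why: Photochemical Wolff rearrangement with ring contraction: excitation of the n→π* band of 13 expels N2 and, because a cyclic diazo ketone is held s-Z, the C1–C5 bond (carbonyl to CMe2) anti to the departing nitrogen shifts in concert to the diazo carbon, so that C4' becomes bonded to C3' and the former carbonyl carbon leaves the ring as the ketene carbon of 14, to which water then adds to give 15. The closest known reaction type is the light-induced contraction of 2-diazocyclopentanones with a quaternary α'-carbon to cyclobutanecarboxylic acids. The cyclobutane is closed by a 1,2-shift (five-membered to four-membered ring) and not by a cyclisation, and the loss of N2 pays for the strain. The only new stereocentre, C3', arises without control on protonation after water addition and as both epimers, which is acceptable because step 10 removes it. The selectivity needed is migration of C4' in preference to 1,2-hydride shift from the C2' methylene (which would give a cyclopentenone) and to O–H insertion; direct singlet excitation of the locked s-Z diazo ketone should secure it, and visible light is chosen so that the tetramethoxynaphthalene, which should absorb only at shorter wavelength, neither filters the light nor sensitises triplet carbene chemistry. The site of contraction is fixed by step 8, and the CMe2 carbon is the only group on the acyl carbon that can migrate. C1' takes no part, carries a silyl ether that excludes retro-aldol cleavage, and should keep its configuration.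

Step 10
Reactants: 15 (1RS,3R)-2,2-dimethyl-3-(1,4,5,8-tetramethoxynaphthalen-2-yl)-3-[(triethylsilyl)oxy]cyclobutane-1-carboxylic acid
Product: 17 (R)-triethyl{[2,2-dimethyl-1-(1,4,5,8-tetramethoxynaphthalen-2-yl)cyclobutyl]oxy}silane, via Barton ester 16 (not isolated)
Conditions: N-hydroxypyridine-2-thione, DCC, DMAP (cat.), CH2Cl2, rt, dark; then t-BuSH, hν (tungsten lamp), rt
Reagents that add atoms: 1-hydroxypyridine-2(1H)-thione, ON1C=CC=CC1=S (atoms in 16 only)
Why: Barton reductive decarboxylation; the secondary cyclobutyl radical does not ring-open and takes hydrogen from the thiol, both epimers of 15 converge on one product, and the visible light used does not excite the arene.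

Step 11
Reactants: 17 (R)-triethyl{[2,2-dimethyl-1-(1,4,5,8-tetramethoxynaphthalen-2-yl)cyclobutyl]oxy}silane
Product: 18 (R)-2,2-dimethyl-1-(1,4,5,8-tetramethoxynaphthalen-2-yl)cyclobutan-1-ol
Conditions: Bu4NF, THF, rt to 40 °C
Reagents that add atoms: none
Why: Fluoride desilylation under non-acidic conditions, so the 1-arylcyclobutanol is not exposed to the ionisation and ring expansion that acid would cause.

Step 12
Reactants: 18 (R)-2,2-dimethyl-1-(1,4,5,8-tetramethoxynaphthalen-2-yl)cyclobutan-1-ol; 19 angelic acid, (Z)-2-methylbut-2-enoic acid
Product: 21 (R)-2,2-dimethyl-1-(1,4,5,8-tetramethoxynaphthalen-2-yl)cyclobutyl (Z)-2-methylbut-2-enoate, via mixed anhydride 20 (not isolated)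
Conditions: 19, 2,4,6-Cl3C6H2COCl, Et3N, toluene, rt; separately 18, n-BuLi, THF, −78 °C; then the anhydride solution, −78 to 0 °C
Reagents that add atoms: 2,4,6-trichlorobenzoyl chloride, O=C(Cl)c1c(Cl)cc(Cl)cc1Cl (atoms in 20 only)
Why: Yamaguchi-type acylation of a preformed lithium alkoxide; the two ortho chlorines steer attack to the angeloyl carbonyl, and the absence of nucleophilic catalysts at low temperature should preserve the Z geometry.

Step 13
Reactants: 21 (R)-2,2-dimethyl-1-(1,4,5,8-tetramethoxynaphthalen-2-yl)cyclobutyl (Z)-2-methylbut-2-enoate
Product: 22 (R)-1-(1,4-dimethoxy-5,8-dioxo-5,8-dihydronaphthalen-2-yl)-2,2-dimethylcyclobutyl (Z)-2-methylbut-2-enoate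
Conditions: (NH4)2Ce(NO3)6, MeCN/H2O, 0 °C, short reaction time
Reagents that add atoms: water, O
Why: Oxidative demethylation of a 1,4-dimethoxyarene by tetravalent cerium, with water supplying the quinone oxygens; the ring without the bulky acyloxyalkyl group is expected to be oxidised, and the regiochemistry is immaterial because both rings end as quinones in 23.

Step 14
Reactants: 22 (R)-1-(1,4-dimethoxy-5,8-dioxo-5,8-dihydronaphthalen-2-yl)-2,2-dimethylcyclobutyl (Z)-2-methylbut-2-enoate
Product: 24 (R)-1-(5,8-dihydroxy-1,4-dioxo-1,4-dihydronaphthalen-2-yl)-2,2-dimethylcyclobutyl (Z)-2-methylbut-2-enoate, via diquinone 23 (not isolated)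
Conditions: AgO, 6 M HNO3, acetone, 0 °C; then aq Na2S2O4 work-up
Reagents that add atoms: water, O
Why: Oxidative demethylation of the remaining dimethoxy ring by argentic oxide (divalent silver) to the diquinone, whose two-electron reduction by dithionite gives the naphthazarin; the medium is oxidising and not Lewis acidic, and the contact time is short, which should spare the tertiary ester and the angelate.

## Compound list

1 | 2,2-dimethylcyclopentane-1,3-dione | CC1(C)C(=O)CCC1=O | starting material
2 | (S)-3-hydroxy-2,2-dimethylcyclopentan-1-one | O[C@H]1CCC(=O)C1(C)C | intermediate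
3 | (S)-3-[(tert-butyldimethylsilyl)oxy]-2,2-dimethylcyclopentan-1-one | CC(C)(C)[Si](C)(C)O[C@H]1CCC(=O)C1(C)C | intermediate
4 | 1,4,5,8-tetramethoxynaphthalene | COc1ccc(OC)c2c(OC)ccc(OC)c12 | starting material
5 | 2-bromo-1,4,5,8-tetramethoxynaphthalene | COc1cc(Br)c(OC)c2c(OC)ccc(OC)c12 | intermediate
6 | (1,4,5,8-tetramethoxynaphthalen-2-yl)lithium | COc1cc([Li])c(OC)c2c(OC)ccc(OC)c12 | intermediate
7 | dichloro(1,4,5,8-tetramethoxynaphthalen-2-yl)cerium | COc1cc([Ce](Cl)Cl)c(OC)c2c(OC)ccc(OC)c12 | intermediate
8 | (1R,3S)-3-[(tert-butyldimethylsilyl)oxy]-2,2-dimethyl-1-(1,4,5,8-tetramethoxynaphthalen-2-yl)cyclopentan-1-ol | CC(C)(C)[Si](C)(C)O[C@H]1CC[C@](O)(c2cc(OC)c3c(OC)ccc(OC)c3c2OC)C1(C)C | intermediate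
9 | (1R,3S)-2,2-dimethyl-1-(1,4,5,8-tetramethoxynaphthalen-2-yl)cyclopentane-1,3-diol | O[C@H]1CC[C@](O)(c2cc(OC)c3c(OC)ccc(OC)c3c2OC)C1(C)C | intermediate
10 | (S)-3-hydroxy-2,2-dimethyl-3-(1,4,5,8-tetramethoxynaphthalen-2-yl)cyclopentan-1-one | O=C1CC[C@](O)(c2cc(OC)c3c(OC)ccc(OC)c3c2OC)C1(C)C | intermediate
11 | (S)-2,2-dimethyl-3-(1,4,5,8-tetramethoxynaphthalen-2-yl)-3-[(triethylsilyl)oxy]cyclopentan-1-one | CC[Si](CC)(CC)O[C@]1(c2cc(OC)c3c(OC)ccc(OC)c3c2OC)CCC(=O)C1(C)C | intermediate
12 | (3S)-2,2-dimethyl-3-(1,4,5,8-tetramethoxynaphthalen-2-yl)-5-(2,2,2-trifluoroacetyl)-3-[(triethylsilyl)oxy]cyclopentan-1-one (enolised, C5 undefined) | CC[Si](CC)(CC)O[C@]1(c2cc(OC)c3c(OC)ccc(OC)c3c2OC)CC(C(=O)C(F)(F)F)C(=O)C1(C)C | intermediate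
13 | (S)-2-diazo-5,5-dimethyl-4-(1,4,5,8-tetramethoxynaphthalen-2-yl)-4-[(triethylsilyl)oxy]cyclopentan-1-one | CC[Si](CC)(CC)O[C@]1(c2cc(OC)c3c(OC)ccc(OC)c3c2OC)CC(=[N+]=[N-])C(=O)C1(C)C | intermediate
14 | (R)-{2,2-dimethyl-3-(1,4,5,8-tetramethoxynaphthalen-2-yl)-3-[(triethylsilyl)oxy]cyclobutylidene}methanone (ketene) | CC[Si](CC)(CC)O[C@]1(c2cc(OC)c3c(OC)ccc(OC)c3c2OC)CC(=C=O)C1(C)C | intermediate
15 | (1RS,3R)-2,2-dimethyl-3-(1,4,5,8-tetramethoxynaphthalen-2-yl)-3-[(triethylsilyl)oxy]cyclobutane-1-carboxylic acid (both C1 epimers) | CC[Si](CC)(CC)O[C@]1(c2cc(OC)c3c(OC)ccc(OC)c3c2OC)CC(C(=O)O)C1(C)C | intermediate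
16 | 2-thioxopyridin-1(2H)-yl (1RS,3R)-2,2-dimethyl-3-(1,4,5,8-tetramethoxynaphthalen-2-yl)-3-[(triethylsilyl)oxy]cyclobutane-1-carboxylate | CC[Si](CC)(CC)O[C@]1(c2cc(OC)c3c(OC)ccc(OC)c3c2OC)CC(C(=O)ON2C=CC=CC2=S)C1(C)C | intermediate
17 | (R)-triethyl{[2,2-dimethyl-1-(1,4,5,8-tetramethoxynaphthalen-2-yl)cyclobutyl]oxy}silane | CC[Si](CC)(CC)O[C@]1(c2cc(OC)c3c(OC)ccc(OC)c3c2OC)CCC1(C)C | intermediate
18 | (R)-2,2-dimethyl-1-(1,4,5,8-tetramethoxynaphthalen-2-yl)cyclobutan-1-ol | O[C@]1(c2cc(OC)c3c(OC)ccc(OC)c3c2OC)CCC1(C)C | intermediate
19 | angelic acid, (Z)-2-methylbut-2-enoic acid | C/C=C(/C)C(=O)O | starting material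
20 | (Z)-2-methylbut-2-enoic 2,4,6-trichlorobenzoic anhydride | C/C=C(/C)C(=O)OC(=O)c1c(Cl)cc(Cl)cc1Cl | intermediate
21 | (R)-2,2-dimethyl-1-(1,4,5,8-tetramethoxynaphthalen-2-yl)cyclobutyl (Z)-2-methylbut-2-enoate | C/C=C(/C)C(=O)O[C@]1(c2cc(OC)c3c(OC)ccc(OC)c3c2OC)CCC1(C)C | intermediate
22 | (R)-1-(1,4-dimethoxy-5,8-dioxo-5,8-dihydronaphthalen-2-yl)-2,2-dimethylcyclobutyl (Z)-2-methylbut-2-enoate | C/C=C(/C)C(=O)O[C@]1(c2cc(OC)c3C(=O)C=CC(=O)c3c2OC)CCC1(C)C | intermediate
23 | (R)-2,2-dimethyl-1-(1,4,5,8-tetraoxo-1,4,5,8-tetrahydronaphthalen-2-yl)cyclobutyl (Z)-2-methylbut-2-enoate | C/C=C(/C)C(=O)O[C@]1(C2=CC(=O)C3=C(C2=O)C(=O)C=CC3=O)CCC1(C)C | intermediate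
24 | (R)-1-(5,8-dihydroxy-1,4-dioxo-1,4-dihydronaphthalen-2-yl)-2,2-dimethylcyclobutyl (Z)-2-methylbut-2-enoate | C/C=C(/C)C(=O)O[C@]1(C2=CC(=O)c3c(O)ccc(O)c3C2=O)CCC1(C)C | target

## Step count and least certain steps

Total: 14 steps. Longest linear sequence: 13 steps (from 1 through steps 1, 2 and 4 to 14); step 3 prepares the aryl bromide on the side branch.

**Step 9 (key step).** The most likely failure is that the excited diazo ketone follows other paths than the 1,2-shift. A hydride shift from the adjacent methylene could take over, or light absorbed by the arene could lead to sensitised triplet carbene chemistry, so that little ketene forms. The fallback is a semibenzilic (quasi-Favorskii) contraction, which forms the same C3'–C4' bond without a carbene. It sets out from 11: the lithium enolate (LiN(SiMe3)2, THF, −78 °C) would be brominated with 1,2-dibromo-1,1,2,2-tetrachloroethane to (3S,5RS)-5-bromo-2,2-dimethyl-3-(1,4,5,8-tetramethoxynaphthalen-2-yl)-3-[(triethylsilyl)oxy]cyclopentan-1-one F1. Hydroxide (KOH, aqueous THF) would then add to the non-enolisable carbonyl, and the CMe2 carbon would shift to the bromine-bearing carbon with loss of bromide. This comes back to the route at 15.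

**Step 4.** The most likely failure is poor or reversed facial selectivity in the aryl addition, since the C3 silyloxy group is the only element that distinguishes the two faces of a ketone flanked by a gem-dimethyl group. Partial enolisation is a second concern. If the aryl group prefers to enter syn to the silyloxy group, the relay centre would be installed with the opposite configuration, starting from 1:
- Reduction with the (S)-oxazaborolidine would give (R)-3-hydroxy-2,2-dimethylcyclopentan-1-one F2.
- Silylation would give (R)-3-[(tert-butyldimethylsilyl)oxy]-2,2-dimethylcyclopentan-1-one F3.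
- Syn addition of 7 would give (1R,3R)-3-[(tert-butyldimethylsilyl)oxy]-2,2-dimethyl-1-(1,4,5,8-tetramethoxynaphthalen-2-yl)cyclopentan-1-ol F4.
- Desilylation would give (1R,3R)-2,2-dimethyl-1-(1,4,5,8-tetramethoxynaphthalen-2-yl)cyclopentane-1,3-diol F5.
- Oxidation as in step 6 comes back to the route at 10.

**Step 12.** The most likely failure is slow acylation of the very hindered alkoxide. Longer times or higher temperatures would then bring Z to E isomerisation, or attack at the wrong carbonyl of the anhydride. The fallback builds the Z-alkene after the ester bond. It sets out from 18: the lithium alkoxide would be acylated with 2-[bis(2,2,2-trifluoroethoxy)phosphoryl]propanoyl chloride, which reacts through a small ketene-like electrophile, to give (R)-2,2-dimethyl-1-(1,4,5,8-tetramethoxynaphthalen-2-yl)cyclobutyl 2-[bis(2,2,2-trifluoroethoxy)phosphoryl]propanoate F6. A Still–Gennari olefination with acetaldehyde (KN(SiMe3)2, 18-crown-6, THF, −78 °C) would then give the Z-enoate and come back to the route at 21.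

**Step 14.** The most likely failure is ionisation of the tertiary ester in nitric acid, or over-oxidation of the diquinone before it is reduced. The fallback removes the two remaining methyl groups without an oxidant. It sets out from 22, where both methoxy groups lie peri to a quinone carbonyl and so should be cleaved by chelation-assisted demethylation with BCl3 in CH2Cl2 at −78 °C. This arrives directly at 24 with no new intermediate.

## Further compounds

F1 | step 9 | (3S,5RS)-5-bromo-2,2-dimethyl-3-(1,4,5,8-tetramethoxynaphthalen-2-yl)-3-[(triethylsilyl)oxy]cyclopentan-1-one | CC[Si](CC)(CC)O[C@]1(c2cc(OC)c3c(OC)ccc(OC)c3c2OC)CC(Br)C(=O)C1(C)C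
F2 | step 4 | (R)-3-hydroxy-2,2-dimethylcyclopentan-1-one | O[C@@H]1CCC(=O)C1(C)C
F3 | step 4 | (R)-3-[(tert-butyldimethylsilyl)oxy]-2,2-dimethylcyclopentan-1-one | CC(C)(C)[Si](C)(C)O[C@@H]1CCC(=O)C1(C)C
F4 | step 4 | (1R,3R)-3-[(tert-butyldimethylsilyl)oxy]-2,2-dimethyl-1-(1,4,5,8-tetramethoxynaphthalen-2-yl)cyclopentan-1-ol | CC(C)(C)[Si](C)(C)O[C@@H]1CC[C@](O)(c2cc(OC)c3c(OC)ccc(OC)c3c2OC)C1(C)C
F5 | step 4 | (1R,3R)-2,2-dimethyl-1-(1,4,5,8-tetramethoxynaphthalen-2-yl)cyclopentane-1,3-diol | O[C@@H]1CC[C@](O)(c2cc(OC)c3c(OC)ccc(OC)c3c2OC)C1(C)C
F6 | step 12 | (R)-2,2-dimethyl-1-(1,4,5,8-tetramethoxynaphthalen-2-yl)cyclobutyl 2-[bis(2,2,2-trifluoroethoxy)phosphoryl]propanoate | CC(C(=O)O[C@]1(c2cc(OC)c3c(OC)ccc(OC)c3c2OC)CCC1(C)C)P(=O)(OCC(F)(F)F)OCC(F)(F)F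
F0 | step 14 | none | none
A1 | alternative 1 | (R)-1-[5,8-bis(methoxymethoxy)-1,4-dioxo-1,4-dihydronaphthalen-2-yl]-2,2-dimethylcyclobutyl (Z)-2-methylbut-2-enoate | C/C=C(/C)C(=O)O[C@]1(C2=CC(=O)c3c(OCOC)ccc(OCOC)c3C2=O)CCC1(C)C
A2 | alternative 1 | 3,6-bis(methoxymethoxy)benzocyclobutene-1,2-dione | COCOc1ccc(OCOC)c2c1C(=O)C2=O
A3 | alternative 1 | (R)-1-ethynyl-2,2-dimethylcyclobutyl (Z)-2-methylbut-2-enoate | C/C=C(/C)C(=O)O[C@]1(C#C)CCC1(C)C
A4 | alternative 1 | 2,2-dimethylcyclobutan-1-one | CC1(C)CCC1=O
A5 | alternative 2 | (S)-2-[2,2-dimethyl-1-(1,4,5,8-tetramethoxynaphthalen-2-yl)cyclobutyl]-4,4,5,5-tetramethyl-1,3,2-dioxaborolane | CC1(C)OB(OC1(C)C)[C@]4(c2cc(OC)c3c(OC)ccc(OC)c3c2OC)CCC4(C)C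
A6 | alternative 2 | (S)-4-methyl-4-(4,4,5,5-tetramethyl-1,3,2-dioxaborolan-2-yl)-1-(1,4,5,8-tetramethoxynaphthalen-2-yl)pentyl N,N-diisopropylcarbamate | CC(C)N(C(C)C)C(=O)O[C@H](c1cc(OC)c2c(OC)ccc(OC)c2c1OC)CCC(C)(C)B1OC(C)(C)C(C)(C)O1
A7 | alternative 3 | (R)-1-[1,4-dihydroxy-5,8-bis(methoxymethoxy)naphthalen-2-yl]-2,2-dimethylcyclobutyl (Z)-2-methylbut-2-enoate | C/C=C(/C)C(=O)O[C@]1(c2cc(O)c3c(OCOC)ccc(OCOC)c3c2O)CCC1(C)C
A8 | alternative 3 | (R)-1-{3-[2,5-bis(methoxymethoxy)phenyl]-3-hydroxy-4-oxocyclobut-1-en-1-yl}-2,2-dimethylcyclobutyl (Z)-2-methylbut-2-enoate (ring carbinol undefined) | C/C=C(/C)C(=O)O[C@]1(C2=CC(O)(c3cc(OCOC)ccc3OCOC)C2=O)CCC1(C)C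
A9 | alternative 3 | (R)-1-(3,4-dioxocyclobut-1-en-1-yl)-2,2-dimethylcyclobutyl (Z)-2-methylbut-2-enoate | C/C=C(/C)C(=O)O[C@]1(C2=CC(=O)C2=O)CCC1(C)C
A10 | alternative 3 | [2,5-bis(methoxymethoxy)phenyl]lithium | [Li]c1cc(OCOC)ccc1OCOC
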